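**Retrosynthetic overview**
1. Andilesin A (24) ⇐ carbonyl reduction at C7′ of cage keto lactone 23.
2. 23 ⇐ intramolecular Diels–Alder reaction of hydroxy dienone 21, forming C8–C3a′ and C12–C6′ (cyclopentane ring C and the bicyclo[2.2.2]octane together).
3. 21 ⇐ photochemical dearomative para-C-alkylation of phenol 7 with iodide 19, forming C11–C4′ and the quaternary C4′.
4. 19 ⇐ formaldehyde ene reaction on alkene 17 ⇐ (R)-carvone; 7 ⇐ atraric acid.
5. Ring order: ring B (bought) → ring A lactone → aromatic ring dearomatised → ring C plus cage in one step.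

Assumption: the enolisable C7a′ of 23 settles in the natural configuration. Locants: drimane-type C1–C12 for the carvone half (C11 = linking CH2, C12 = former C8 methyl), primed phthalide locants for the aromatic half.

**Fragment 1 (aromatic)**

Step 1
Reactants: 1 atraric acid (methyl 2,4-dihydroxy-3,6-dimethylbenzoate)
Product: 2 methyl 5-formyl-2,4-dihydroxy-3,6-dimethylbenzoate
Conditions: Cl2CHOMe, TiCl4, CH2Cl2, 0 °C; aq. HCl
Reagents that add atoms: dichloromethyl methyl ether COC(Cl)Cl; water O
Why: Rieche formylation; the titanium phenoxide delivers the electrophile to C5, the only unsubstituted ring carbon (ortho to the 4-OH).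

Step 2
Reactants: 2 methyl 5-formyl-2,4-dihydroxy-3,6-dimethylbenzoate
Product: 3 methyl 2,4-dihydroxy-3,5,6-trimethylbenzoate
Conditions: Et3SiH, CF3CO2H, CH2Cl2, 25 °C
Reagents that add atoms: none
Why: Ionic hydrogenation (silane/acid) of an electron-rich ortho-hydroxy benzaldehyde runs through the benzylic cation to the aryl methyl group.

Step 3
Reactants: 3 methyl 2,4-dihydroxy-3,5,6-trimethylbenzoate
Product: 4 methyl 2,4-dimethoxy-3,5,6-trimethylbenzoate
Conditions: MeI, K2CO3, DMF, 60 °C
Reagents that add atoms: iodomethane CI
Why: Williamson O-methylation of both phenols masks them for the benzylic lithiation.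

Step 4
Reactants: 4 methyl 2,4-dimethoxy-3,5,6-trimethylbenzoate
Product: 6 5,7-dimethoxy-4,6-dimethylphthalide, via hydroxymethyl benzoate 5 (not isolated)
Conditions: LiN(iPr)2, THF, −78 °C; 2-(phenylsulfonyl)-3-phenyloxaziridine, −78 → 25 °C; H2O
Reagents that add atoms: 2-(phenylsulfonyl)-3-phenyloxaziridine O=S(=O)(c1ccccc1)N1OC1c1ccccc1
Why: Lateral (benzylic) lithiation of the ortho-toluate, oxaziridine hydroxylation at the benzylic carbon and lactonisation of alkoxide 5 onto the ester give the phthalide.

Step 5
Reactants: 6 5,7-dimethoxy-4,6-dimethylphthalide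
Product: 7 7-hydroxy-5-methoxy-4,6-dimethylphthalide
Conditions: BCl3, CH2Cl2, −78 → 0 °C; H2O
Reagents that add atoms: none
Why: Chelation-controlled Lewis-acid demethylation; BCl3 bound to the lactone carbonyl cleaves only the peri 7-methyl ether.

**Fragment 2 (terpenoid)**

Step 6
Reactants: 8 (R)-(−)-carvone
Product: 9 (5R,6S)-6-methylcarvone
Conditions: LiN(iPr)2, THF, −78 °C; MeI, −78 → 0 °C
Reagents that add atoms: iodomethane CI
Why: Kinetic α′-enolate alkylation of the enone; the new C6 centre is levelled again in step 7, so its ratio does not matter.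

Step 7
Reactants: 9 (5R,6S)-6-methylcarvone
Product: 10 (5S,6S)-6-allyl-6-methylcarvone
Conditions: LiN(iPr)2, THF–DMPU, −78 °C; allyl bromide, −78 → 0 °C
Reagents that add atoms: allyl bromide C=CCBr
Why: Second α′-enolate alkylation; allyl bromide enters anti to the adjacent isopropenyl group, so the quaternary carbon (later C10) carries methyl cis and allyl trans to isopropenyl (control by the carvone stereocentre, later C5).

Step 8
Reactants: 10 (5S,6S)-6-allyl-6-methylcarvone
Product: 11 6-(3-hydroxypropyl)-6-methylcarvone
Conditions: Cy2BH, THF, 0 °C; Me3NO·2H2O, 65 °C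
Reagents that add atoms: trimethylamine N-oxide C[N+](C)(C)[O-]
Why: Chemoselective hydroboration of the monosubstituted alkene by the hindered dialkylborane; amine-oxide oxidation avoids alkaline-peroxide epoxidation of the enone.

Step 9
Reactants: 11 6-(3-hydroxypropyl)-6-methylcarvone
Product: 12 6-(2-carboxyethyl)-6-methylcarvone
Conditions: TEMPO (cat.), PhI(OAc)2, MeCN–H2O, 25 °C
Reagents that add atoms: water O
Why: Nitroxyl-catalysed oxidation of the primary alcohol through the aldehyde hydrate to the acid; the alkenes and the enone are inert.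

Step 10
Reactants: 12 6-(2-carboxyethyl)-6-methylcarvone
Product: 13 enone lactone (trans-fused ring A ε-lactone on the carvone ring)
Conditions: Co(salen) = Co(C16H14N2O2) (divalent cobalt, cat.), N-fluoro-2,4,6-trimethylpyridinium tetrafluoroborate, (Me2SiH)2O, PhCF3, 25 °C
Reagents that add atoms: none
Why: Cobalt-hydride hydrogen-atom transfer to the isopropenyl group, radical–polar crossover and capture by the carboxylic acid (Markovnikov hydroacyloxylation) close the ε-lactone without a free carbocation, so no hydride shift to a smaller lactone is expected.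

Step 11
Reactants: 13 enone lactone
Product: 15 alkene lactone (C8=C9 alkene), via tosylhydrazone 14 (not isolated)
Conditions: TsNHNH2, TsOH (cat.), THF, 60 °C; catecholborane, 0 °C; NaOAc·3H2O, 65 °C
Reagents that add atoms: none
Why: Kabalka reductive transposition; hydride reduction of the enone tosylhydrazone, sulfinate loss and retro-ene loss of N2 from the allylic diazene move the alkene to C8=C9 (no new stereocentre).

Step 12
Reactants: 15 alkene lactone
Product: 17 dienyl lactone (C1=C2 enoate and C8=C9 alkene), via phenylselenide 16 (not isolated)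
Conditions: LiN(iPr)2, THF, −78 °C; PhSeBr; H2O2, pyridine, CH2Cl2, 0 °C
Reagents that add atoms: none
Why: α-Selenenylation of the lactone enolate and selenoxide syn-elimination give the ring (cis) enoate of ring A.

Step 13
Reactants: 17 dienyl lactone
Product: 18 lactone alcohol (9-epi-albicanol type: C9 CH2OH α, H β; C8 exocyclic methylene)
Conditions: (CH2O)n, Me2AlCl, CH2Cl2, −78 → 0 °C
Reagents that add atoms: formaldehyde C=O
Why: Lewis-acid carbonyl-ene reaction; formaldehyde bonds to the less substituted alkene carbon C9 on the α-face, anti to the axial C10 methyl, and takes a hydrogen from the C8 methyl, which sets C9 and the exocyclic alkene.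

Step 14
Reactants: 18 lactone alcohol
Product: 19 lactone iodide
Conditions: PPh3, I2, imidazole, CH2Cl2, 0 → 25 °C
Reagents that add atoms: iodine II
Why: Appel iodination (SN2 at the primary carbinol) gives the radical precursor without touching C9.

**Union and endgame**

Step 15
Reactants: 19 lactone iodide; 7 7-hydroxy-5-methoxy-4,6-dimethylphthalide
Product: 20 para-dienone (4′R epimer drawn; formed with its 4′S epimer)
Conditions: 7 (2 equiv), Cs2CO3, DMSO (degassed), 390 nm LED, 20 °C
Reagents that add atoms: none
Why: Proposed new method: near-UV excitation turns the caesium phenolate of 7 into a strong one-electron donor that cleaves the C–I bond of 19 by dissociative electron transfer, and the primary alkyl radical combines with the persistent phenoxyl radical at the para carbon C4′ (highest spin density; the ortho carbons are shielded between two oxygens or acylated) to give the dearomatised 4,4-disubstituted cyclohexa-2,5-dienone with the C11–C4′ bond (no facial control expected, about 1:1 at C4′); closest known reaction types are photostimulated radical-nucleophilic (SRN1) C-alkylation of phenoxides and the photoinduced dearomative alkylation of 2-naphtholates through electron donor–acceptor complexes.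

Step 16
Reactants: 20 para-dienone
Product: 23 7′-dehydroandilesin A (cage keto lactone), via hydroxy dienone 21 (not isolated), via enol cycloadduct 22 (not isolated)
Conditions: LiCl, DMF, 100 °C; AcOH; 130 °C
Reagents that add atoms: none
Why: Krapcho-type SN2 O-demethylation unmasks the 1,3-dione, whose hydroxy-dienone tautomer 21 undergoes an intramolecular Diels–Alder reaction with the exocyclic alkene; the axial C11 tether holds the diene under the α-face of C8=C12, so only the 4′R epimer can react (the 4′S epimer is left behind and removed), C8, C3a′ and C6′ are set together, and ketonisation of enol 22 puts the enolisable C7a′ in its thermodynamic orientation.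

Step 17
Reactants: 23 7′-dehydroandilesin A
Product: 24 andilesin A
Conditions: NaBH4, CeCl3·7H2O, MeOH, −40 °C
Reagents that add atoms: none
Why: Luche-type 1,2-reduction; the C5′ ketone (two quaternary neighbours) and the enoate are left, and hydride adds to C7′ anti to the lactone carbonyl on C7a′ (from the side of the C8–C12 bridge), giving the natural carbinol.

**Compound list**

1 | atraric acid (methyl 2,4-dihydroxy-3,6-dimethylbenzoate) | COC(=O)c1c(C)cc(O)c(C)c1O | starting material
2 | methyl 5-formyl-2,4-dihydroxy-3,6-dimethylbenzoate | COC(=O)c1c(C)c(C=O)c(O)c(C)c1O | intermediate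
3 | methyl 2,4-dihydroxy-3,5,6-trimethylbenzoate | COC(=O)c1c(C)c(C)c(O)c(C)c1O | intermediate
4 | methyl 2,4-dimethoxy-3,5,6-trimethylbenzoate | COC(=O)c1c(C)c(C)c(OC)c(C)c1OC | intermediate
5 | methyl 2-(hydroxymethyl)-4,6-dimethoxy-3,5-dimethylbenzoate (formed as its lithium alkoxide) | COC(=O)c1c(CO)c(C)c(OC)c(C)c1OC | intermediate
6 | 5,7-dimethoxy-4,6-dimethylphthalide | COc1c(C)c(OC)c2C(=O)OCc2c1C | intermediate
7 | 7-hydroxy-5-methoxy-4,6-dimethylphthalide | COc1c(C)c(O)c2C(=O)OCc2c1C | intermediate
8 | (R)-(−)-carvone | CC1=CC[C@H](CC1=O)C(C)=C | starting material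
9 | (5R,6S)-6-methylcarvone (methyl trans to isopropenyl) | C[C@H]1[C@H](C(C)=C)CC=C(C)C1=O | intermediate
10 | (5S,6S)-6-allyl-6-methylcarvone (allyl trans, methyl cis to isopropenyl) | C=CC[C@@]1(C)[C@H](C(C)=C)CC=C(C)C1=O | intermediate
11 | 6-(3-hydroxypropyl)-6-methylcarvone (configuration as 10) | OCCC[C@@]1(C)[C@H](C(C)=C)CC=C(C)C1=O | intermediate
12 | 6-(2-carboxyethyl)-6-methylcarvone (configuration as 10) | OC(=O)CC[C@@]1(C)[C@H](C(C)=C)CC=C(C)C1=O | intermediate
13 | enone lactone: trans-fused 1,1,5a,7-tetramethyl-1,4,5,5a,9,9a-hexahydro-2-benzoxepine-3,6-dione (5a-methyl and 9a-H anti) | CC1(C)OC(=O)CC[C@@]2(C)[C@H]1CC=C(C)C2=O | intermediate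
14 | 6-(p-toluenesulfonyl)hydrazone of 13 | CC1(C)OC(=O)CC[C@@]2(C)[C@H]1CC=C(C)C2=NNS(=O)(=O)c1ccc(C)cc1 | intermediate
15 | alkene lactone: trans-fused 1,1,5a,7-tetramethyl-4,5,5a,8,9,9a-hexahydro-1H-2-benzoxepin-3-one | CC1(C)OC(=O)CC[C@@]2(C)[C@H]1CCC(C)=C2 | intermediate
16 | 4-(phenylselanyl) derivative of 15 (C4 epimers) | CC1(C)OC(=O)C([Se]c3ccccc3)C[C@@]2(C)[C@H]1CCC(C)=C2 | intermediate
17 | dienyl lactone: trans-fused 1,1,5a,7-tetramethyl-5a,8,9,9a-tetrahydro-1H-2-benzoxepin-3-one | CC1(C)OC(=O)C=C[C@@]2(C)[C@H]1CCC(C)=C2 | intermediate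
18 | lactone alcohol: 6-(hydroxymethyl)-1,1,5a-trimethyl-7-methylidene analogue of 17, CH2OH on the face opposite the 5a-methyl | CC1(C)OC(=O)C=C[C@@]2(C)[C@H]1CCC(=C)[C@H]2CO | intermediate
19 | lactone iodide: 6-(iodomethyl) analogue of 18 | CC1(C)OC(=O)C=C[C@@]2(C)[C@H]1CCC(=C)[C@H]2CI | intermediate
20 | para-dienone: (4′R)-5′-methoxy-4′,6′-dimethyl-3′,4′-dihydro-2-benzofuran-1′,7′-dione carrying at C4′ the C11 methylene of 19 | CC1(C)OC(=O)C=C[C@@]2(C)[C@H]1CCC(=C)[C@H]2C[C@@]3(C)C(OC)=C(C)C(=O)C4=C3COC4=O | intermediate
21 | hydroxy dienone: 7′-hydroxy-5′-oxo tautomer formed by O-demethylation of 20 | CC1(C)OC(=O)C=C[C@@]2(C)[C@H]1CCC(=C)[C@H]2C[C@@]3(C)C(=O)C(C)=C(O)C4=C3COC4=O | intermediate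
22 | enol cycloadduct: C7a′=C7′ enol of 23 | CC1(C)OC(=O)C=C[C@@]2(C)[C@H]1CC[C@]13C[C@]4(C)C(=O)[C@](C)(C[C@@H]21)[C@]31COC(=O)C1=C4O | intermediate
23 | 7′-dehydroandilesin A (cage β-keto lactone) | CC1(C)OC(=O)C=C[C@@]2(C)[C@H]1CC[C@]13C[C@]4(C)C(=O)[C@](C)(C[C@@H]21)[C@]31COC(=O)[C@H]1C4=O | intermediate
24 | andilesin A | CC1(C)OC(=O)C=C[C@@]2(C)[C@H]1CC[C@]13C[C@]4(C)C(=O)[C@](C)(C[C@@H]21)[C@]31COC(=O)[C@H]1[C@H]4O | target

**Step count:** 17 steps in total; longest linear sequence 12 steps (steps 6–17 from (R)-carvone).

**Steps most likely to fail**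

Step 15 (the new photochemical coupling). Risks are O-alkylation, reduction of the radical, and the expected 1:1 ratio at C4′, which caps the useful yield near half. The fallback uses known chemistry and sets out from alcohol 18 and phenol 7. A Mitsunobu etherification (PPh3, DIAD, THF) gives the 7-O-alkyl aryl ether F2. Irradiation at 254 nm in MeCN then effects a photo-Claisen rearrangement (C–O homolysis and in-cage recombination at the para carbon). This comes back to the route at dienone 20.

Step 16 (intramolecular Diels–Alder reaction). It must join two quaternary carbons with an unactivated alkene, and only one C4′ epimer is competent. The fallback sets out from hydroxy dienone 21, made from 20 as before. It closes the same two bonds stepwise by a redox-neutral radical cyclisation of the 1,3-dicarbonyl: Ir[dF(CF3)ppy]2(dtbbpy)PF6 (trivalent iridium), K2HPO4, MeCN, 450 nm. Enolate oxidation gives the C6′ radical, which adds to C12; the tertiary C8 radical closes onto C3a′, and the resulting α-dicarbonyl radical is reduced and protonated. No new isolable compound is made (F0), and the route is rejoined at 23.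

Step 13 (ene reaction). Hydrogen transfer from the ring CH2 instead of the methyl would give the endocyclic alkene. The fallback sets out from 17. Formaldehyde addition with one equivalent of Me2AlCl at −78 °C is stopped at the syn chlorohydrin F1 (C8 chloride and C9 CH2OH cis). E2 dehydrochlorination (DBU, toluene, 80 °C) follows. The equatorial tertiary chloride has anti-periplanar hydrogens only on the methyl group, so only the exocyclic alkene forms. The route is rejoined at 18.

**Further compounds**

F1 | step 13 | chlorohydrin: 7-chloro-6-(hydroxymethyl)-1,1,5a,7-tetramethyl-5a,6,7,8,9,9a-hexahydro-1H-2-benzoxepin-3-one (Cl and CH2OH cis) | CC1(C)OC(=O)C=C[C@@]2(C)[C@H]1CC[C@@](C)(Cl)[C@H]2CO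
F2 | step 15 | aryl ether: 7-O-alkyl ether of phenol 7 with the C11 methylene of 18 | CC1(C)OC(=O)C=C[C@@]2(C)[C@H]1CCC(=C)[C@H]2COc1c(C)c(OC)c(C)c2COC(=O)c12
F0 | step 16 | none | none
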